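**Plan**
- Retrosynthesis: the chain is cut at C11=C12 (Wittig) and at C7=C8 (vinylogous Horner–Wadsworth–Emmons). The C10′ aldehyde is carried as a dioxolane. This leads back to a C10 ring aldehyde (ring plus C7).
- Enabling feature: C5 and C6 of the cyclohexane ring form a vicinal bis-tertiary diol, which is the retron of a 1,2-dione. The other four ring atoms, C1–C4 with the gem-dimethyl group on C1, map onto 4-methylpenta-1,3-diene. Cutting C4–C5 and C1–C6 gives these two pieces.
- Forward, ring: dione, diene and B2pin2 under Ni(0) should close the only ring in one operation, a reductive [4+2]. Two electrophilic carbonyl carbons are joined to the two diene termini, and the B–B bond supplies the electrons.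
- Helpers: the C2=C3 alkene is hydrogenated, the O–B esters are hydrolysed, and the diethyl acetal at C7 is hydrolysed.
- Forward, chain: C10 aldehyde, then C15 dienoate, C15 phosphonium salt, C27 acetal and target. The C12 partner comes from the C10 dialdehyde.
- Stereochemistry: C5 comes from the chiral ligand on nickel. C6 follows by relay from the transient C3–B centre through a non-chelated allylboration, which gives the trans diol. The alkenes are E from the olefination selectivity and thermal or iodine equilibration.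

Key step: step 2

Remark: carotenoid numbering is used (ring C1–C6, gem-dimethyl on C1, chain C7 to C10′); the SMILES is read as (5R,6R) with trans hydroxyl groups and seven E chain alkenes; the ligand enantiomer used in step 2 is the one that delivers 5R.

Step 1
Reactants: 1 1,1-diethoxybut-2-yne
Product: 2 1,1-diethoxybutane-2,3-dione
Conditions: RuO2·xH2O (2 mol %), NaIO4 (2.2 equiv), NaHCO3, EtOAc/MeCN/H2O, 0 °C
Reagents that add atoms: sodium periodate, [Na+].[O-]I(=O)(=O)=O
Why: Catalytic ruthenium tetroxide oxidises internal alkynes to 1,2-diketones (alkyne-to-α-diketone oxidation), and the bicarbonate buffer should keep the acetal intact.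

Step 2
Reactants: 2 1,1-diethoxybutane-2,3-dione; 3 4-methylpenta-1,3-diene; 4 bis(pinacolato)diboron
Product: 7 (1R,2R)-1-(diethoxymethyl)-2,6,6-trimethylcyclohex-4-ene-1,2-diol, via keto allylboronate 5 (not isolated), via cyclic bis-borate 6 (not isolated)
Conditions: Ni(cod)2 (10 mol %), TADDOL-derived phenylphosphonite (12 mol %, using the enantiomer that gives (1R,2R)-7), 4 (1.2 equiv), 3 (3 equiv), toluene, slow addition of 2, rt then 60 °C; then MeOH/H2O, rt
Reagents that add atoms: none
Why: Proposed new method: Ni(0)·L* should couple the unsubstituted terminus C4 of 3 oxidatively with the methyl-ketone carbon C5 of 2 to an oxanickelacycle (C4–C5 bond), B2pin2 then cleaves the Ni–O bond and C–B reductive elimination at C3 gives 5, whose γ-carbon C1 adds with allyl transposition to the neighbouring ketone C6 (C1–C6 bond) to give 6, so that two electrophilic carbonyl carbons are joined to one diene at the expense of the B–B bond. The closest known reaction types are the nickel-catalysed three-component borylative coupling of ketones, 1,3-dienes and B2pin2 (which stops at the 3-boryl stage), the allylboration of ketones and the ruthenium(0)-catalysed diene–1,2-dione [4+2] cycloaddition, and the new element is that a second carbonyl group in the same molecule intercepts the allylboronate. The single ring closes 6-exo-trig at C6=O with the allyl unit C1–C3 ending inside the ring, through a closed boat-like B–O=C transition state of bicyclo[2.2.2]octane shape that leaves the cis C2=C3 alkene. C5 is set by the chiral ligand, which selects the face of the methyl ketone in the oxidative coupling. C6 is set by relay: in the nickelacycle the alkenyl group on C3 should lie trans to the bulky acyl group on C5, the resulting C3–B centre delivers C1 suprafacially to one face of C6=O, and because tricoordinate boron binds only O6 and cannot chelate O5, the C5–OBpin and C6=O dipoles stand anti and the small O5 rather than the C5 methyl faces the C1 methyl, which together should give the trans diol. The step needs site selectivity between two ketones and two diene termini, and the branched diethoxymethyl group shields C6 so that nickel takes the methyl ketone, while the gem-dimethyl terminus C1 cannot compete with the CH2 terminus C4 for the first bond yet is the obligatory γ-carbon of the second.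

Step 3
Reactants: 7 (1R,2R)-1-(diethoxymethyl)-2,6,6-trimethylcyclohex-4-ene-1,2-diol
Product: 8 (1R,2R)-1-(diethoxymethyl)-2,6,6-trimethylcyclohexane-1,2-diol
Conditions: H2 (1 atm), 10% Pd/C, EtOAc, rt
Reagents that add atoms: none
Why: Heterogeneous catalytic hydrogenation removes the helper alkene C2=C3 without touching the acetal, the tertiary alcohols or either stereocentre.

Step 4
Reactants: 8 (1R,2R)-1-(diethoxymethyl)-2,6,6-trimethylcyclohexane-1,2-diol
Product: 9 (1R,2R)-1,2-dihydroxy-2,6,6-trimethylcyclohexane-1-carbaldehyde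
Conditions: 1 M aq HCl, THF, rt
Reagents that add atoms: water, O
Why: Acid-catalysed acetal hydrolysis frees the C7 aldehyde, and C6 bears no hydrogen and so cannot epimerise, while the dilute acid at rt should be too mild for a pinacol shift of the diol.

Step 5
Reactants: 9 (1R,2R)-1,2-dihydroxy-2,6,6-trimethylcyclohexane-1-carbaldehyde; 10 triethyl 3-methyl-4-phosphonocrotonate (commercial E/Z mixture, E form drawn)
Product: 11 ethyl (2E,4E)-5-[(1R,2R)-1,2-dihydroxy-2,6,6-trimethylcyclohexyl]-3-methylpenta-2,4-dienoate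
Conditions: 10 (3.3 equiv), LiHMDS (3.2 equiv), THF/DMPU, −78 to 0 °C
Reagents that add atoms: none
Why: The vinylogous Horner–Wadsworth–Emmons olefination should give the (7E,9E)-dienoate because the phosphonate anion equilibrates to the E form and the elimination is E-selective, with the excess anion covering the two free hydroxyl groups.

Step 6
Reactants: 11 ethyl (2E,4E)-5-[(1R,2R)-1,2-dihydroxy-2,6,6-trimethylcyclohexyl]-3-methylpenta-2,4-dienoate
Product: 12 (1R,2R)-1-[(1E,3E)-5-hydroxy-3-methylpenta-1,3-dien-1-yl]-2,6,6-trimethylcyclohexane-1,2-diol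
Conditions: DIBAL-H (5 equiv), CH2Cl2, −78 to −20 °C; aq Rochelle salt
Reagents that add atoms: none
Why: DIBAL-H reduces a dienoate in 1,2-fashion to the allylic alcohol without changing the alkene geometry.

Step 7
Reactants: 12 (1R,2R)-1-[(1E,3E)-5-hydroxy-3-methylpenta-1,3-dien-1-yl]-2,6,6-trimethylcyclohexane-1,2-diol
Product: 14 [(2E,4E)-5-[(1R,2R)-1,2-dihydroxy-2,6,6-trimethylcyclohexyl]-3-methylpenta-2,4-dien-1-yl]triphenylphosphonium bromide, via dienyl bromide 13 (not isolated)
Conditions: CBr4 (1.1 equiv), PPh3 (2.5 equiv), CH2Cl2, 0 °C to rt, dark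
Reagents that add atoms: triphenylphosphine, c1ccc(cc1)P(c1ccccc1)c1ccccc1; carbon tetrabromide, BrC(Br)(Br)Br
Why: The neutral Appel reaction converts only the primary allylic alcohol, since the two hindered tertiary alcohols do not react, and the excess phosphine quaternises the labile bromide in the same flask.

Step 8
Reactants: 15 (2E,4E,6E)-2,7-dimethylocta-2,4,6-trienedial; 16 (1,3-dioxolan-2-ylmethyl)triphenylphosphonium bromide
Product: 17 (2E,4E,6E,8E)-9-(1,3-dioxolan-2-yl)-2,7-dimethylnona-2,4,6,8-tetraenal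
Conditions: 16, KOtBu, THF, 0 °C, added to 15 (3 equiv); then I2 (cat.), CH2Cl2, daylight
Reagents that add atoms: none
Why: The Wittig two-carbon homologation with the acetal ylide is held at mono-olefination by the excess of the symmetrical dialdehyde, and iodine equilibrates the new alkene to E.

Step 9
Reactants: 14 the C15 phosphonium bromide; 17 (2E,4E,6E,8E)-9-(1,3-dioxolan-2-yl)-2,7-dimethylnona-2,4,6,8-tetraenal
Product: 18 ethylene acetal of (5R,6R)-5,6-dihydroxy-5,6-dihydro-10′-apo-β-caroten-10′-al (all-E)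
Conditions: NaOMe, MeOH/CH2Cl2, 0 °C to rt; then EtOH, reflux, dark, Ar
Reagents that add atoms: none
Why: The Wittig reaction of the semi-stabilised dienyl ylide forms C11=C12 in the presence of free tertiary alcohols, and the hindered 11Z isomer should relax thermally to all-E.

Step 10
Reactants: 18 ethylene acetal of (5R,6R)-5,6-dihydroxy-5,6-dihydro-10′-apo-β-caroten-10′-al
Product: 19 (5R,6R)-5,6-dihydroxy-5,6-dihydro-10′-apo-β-caroten-10′-al (target)
Conditions: 0.1 M aq HCl, THF, 0 °C to rt, dark, Ar
Reagents that add atoms: water, O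
Why: A polyenyl acetal hydrolyses through a strongly stabilised cation under very dilute acid, which should leave the 5,6-diol untouched and lets any residual 11′Z enal relax to E.

**Compound list**
1 | 1,1-diethoxybut-2-yne | CC#CC(OCC)OCC | starting material
2 | 1,1-diethoxybutane-2,3-dione | CCOC(OCC)C(=O)C(C)=O | intermediate
3 | 4-methylpenta-1,3-diene | CC(C)=CC=C | starting material
4 | bis(pinacolato)diboron | CC1(C)OB(OC1(C)C)B1OC(C)(C)C(C)(C)O1 | starting material
5 | (3R,5R)-1,1-diethoxy-3,7-dimethyl-5-(pinacolatoboryl)-3-(pinacolatoboryloxy)oct-6-en-2-one | CCOC(OCC)C(=O)[C@](C)(OB1OC(C)(C)C(C)(C)O1)C[C@H](C=C(C)C)B1OC(C)(C)C(C)(C)O1 | intermediate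
6 | (1R,2R)-1-(diethoxymethyl)-2,6,6-trimethylcyclohex-4-ene-1,2-diyl bis(pinacol borate) | CCOC(OCC)[C@@]1(OB2OC(C)(C)C(C)(C)O2)C(C)(C)C=CC[C@@]1(C)OB1OC(C)(C)C(C)(C)O1 | intermediate
7 | (1R,2R)-1-(diethoxymethyl)-2,6,6-trimethylcyclohex-4-ene-1,2-diol | CCOC(OCC)[C@@]1(O)C(C)(C)C=CC[C@@]1(C)O | intermediate
8 | (1R,2R)-1-(diethoxymethyl)-2,6,6-trimethylcyclohexane-1,2-diol | CCOC(OCC)[C@@]1(O)C(C)(C)CCC[C@@]1(C)O | intermediate
9 | (1R,2R)-1,2-dihydroxy-2,6,6-trimethylcyclohexane-1-carbaldehyde | O=C[C@@]1(O)C(C)(C)CCC[C@@]1(C)O | intermediate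
10 | triethyl 3-methyl-4-phosphonocrotonate (E form drawn) | CCOC(=O)/C=C(\C)CP(=O)(OCC)OCC | starting material
11 | ethyl (2E,4E)-5-[(1R,2R)-1,2-dihydroxy-2,6,6-trimethylcyclohexyl]-3-methylpenta-2,4-dienoate | CCOC(=O)/C=C(C)/C=C/[C@@]1(O)C(C)(C)CCC[C@@]1(C)O | intermediate
12 | (1R,2R)-1-[(1E,3E)-5-hydroxy-3-methylpenta-1,3-dien-1-yl]-2,6,6-trimethylcyclohexane-1,2-diol | OC/C=C(C)/C=C/[C@@]1(O)C(C)(C)CCC[C@@]1(C)O | intermediate
13 | (1R,2R)-1-[(1E,3E)-5-bromo-3-methylpenta-1,3-dien-1-yl]-2,6,6-trimethylcyclohexane-1,2-diol | BrC/C=C(C)/C=C/[C@@]1(O)C(C)(C)CCC[C@@]1(C)O | intermediate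
14 | [(2E,4E)-5-[(1R,2R)-1,2-dihydroxy-2,6,6-trimethylcyclohexyl]-3-methylpenta-2,4-dien-1-yl]triphenylphosphonium bromide | [Br-].C(/C=C(C)/C=C/[C@@]1(O)C(C)(C)CCC[C@@]1(C)O)[P+](c1ccccc1)(c1ccccc1)c1ccccc1 | intermediate
15 | (2E,4E,6E)-2,7-dimethylocta-2,4,6-trienedial | O=C/C(C)=C/C=C/C=C(C)/C=O | starting material
16 | (1,3-dioxolan-2-ylmethyl)triphenylphosphonium bromide | [Br-].C1COC(C[P+](c2ccccc2)(c2ccccc2)c2ccccc2)O1 | starting material
17 | (2E,4E,6E,8E)-9-(1,3-dioxolan-2-yl)-2,7-dimethylnona-2,4,6,8-tetraenal | O=C/C(C)=C/C=C/C=C(C)/C=C/C1OCCO1 | intermediate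
18 | (1R,2R)-1-[(1E,3E,5E,7E,9E,11E,13E)-14-(1,3-dioxolan-2-yl)-3,7,12-trimethyltetradeca-1,3,5,7,9,11,13-heptaen-1-yl]-2,6,6-trimethylcyclohexane-1,2-diol | CC(/C=C/C2OCCO2)=C\C=C\C=C(C)\C=C\C=C(C)\C=C\[C@@]1(O)C(C)(C)CCC[C@@]1(C)O | intermediate
19 | (5R,6R)-5,6-dihydroxy-5,6-dihydro-10′-apo-β-caroten-10′-al | CC(/C=C/C=O)=C\C=C\C=C(C)\C=C\C=C(C)\C=C\[C@@]1(O)C(C)(C)CCC[C@@]1(C)O | target

Total step count: 10. Longest linear sequence: 9 (steps 1–7, 9, 10).

**Steps most likely to fail**

Step 2.
- What may go wrong: the dione may be reduced at nickel or by the diboron reagent to an enediol bis-borate before it meets the diene. Nickel may engage the hindered ketone. The boat-shaped allylboration may be too slow. The ligand may give poor facial selectivity.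
- Fallback (known chemistry, from 3 back to 9): a Diels–Alder reaction of 3 with ethyl but-2-ynoate (AlCl3, or 150 °C in a sealed tube) should form the same two ring bonds in ethyl 2,6,6-trimethylcyclohexa-1,4-diene-1-carboxylate F1. RhCl(PPh3)3/H2 saturates only the disubstituted alkene to ethyl 2,6,6-trimethylcyclohex-1-ene-1-carboxylate F2. LiAlH4 gives (2,6,6-trimethylcyclohex-1-en-1-yl)methanol F3. Sharpless epoxidation with L-(+)-diethyl tartrate sets both centres in [(1S,6S)-2,2,6-trimethyl-7-oxabicyclo[4.1.0]heptan-1-yl]methanol F4. Parikh–Doering oxidation gives (1R,6S)-2,2,6-trimethyl-7-oxabicyclo[4.1.0]heptane-1-carbaldehyde F5. Dilute HClO4 in THF/H2O opens the oxirane at C5 with inversion to 9.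

Step 5.
- What may go wrong: the doubly neopentyl aldehyde may add the phosphonate anion slowly. The lithium alkoxide of the α-hydroxy aldehyde may then undergo an α-ketol shift with ring expansion.
- Fallback (from 9 back to 11, cross-coupling in place of olefination): Ohira–Bestmann homologation (K2CO3, MeOH) gives (1S,2R)-1-ethynyl-2,6,6-trimethylcyclohexane-1,2-diol F6. Palladium-catalysed hydrostannation (Bu3SnH, PdCl2(PPh3)2) gives (1R,2R)-2,6,6-trimethyl-1-[(E)-2-(tributylstannyl)ethenyl]cyclohexane-1,2-diol F7. Stille coupling with ethyl (E)-3-iodobut-2-enoate proceeds with retention at both alkenes and gives 11.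

Step 7.
- What may go wrong: the dienyl bromide may ionise. This would scramble the alkene geometry or cause loss of the tertiary allylic hydroxyl group at C6.
- Fallback (from 12 back to 18, a sulfone-based olefination that avoids an allylic halide): Mitsunobu reaction with 1-phenyl-1H-tetrazole-5-thiol gives the dienyl tetrazolyl sulfide F8. Molybdate/H2O2 gives the dienyl tetrazolyl sulfone F9. Julia–Kocienski olefination (KHMDS, THF, −78 °C) with 17, followed by thermal equilibration, gives 18.

**Further compounds**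
F1 | step 2 | ethyl 2,6,6-trimethylcyclohexa-1,4-diene-1-carboxylate | CCOC(=O)C1=C(C)CC=CC1(C)C
F2 | step 2 | ethyl 2,6,6-trimethylcyclohex-1-ene-1-carboxylate | CCOC(=O)C1=C(C)CCCC1(C)C
F3 | step 2 | (2,6,6-trimethylcyclohex-1-en-1-yl)methanol | OCC1=C(C)CCCC1(C)C
F4 | step 2 | [(1S,6S)-2,2,6-trimethyl-7-oxabicyclo[4.1.0]heptan-1-yl]methanol | OC[C@]12O[C@@]1(C)CCCC2(C)C
F5 | step 2 | (1R,6S)-2,2,6-trimethyl-7-oxabicyclo[4.1.0]heptane-1-carbaldehyde | O=C[C@]12O[C@@]1(C)CCCC2(C)C
F6 | step 5 | (1S,2R)-1-ethynyl-2,6,6-trimethylcyclohexane-1,2-diol | C#C[C@@]1(O)C(C)(C)CCC[C@@]1(C)O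
F7 | step 5 | (1R,2R)-2,6,6-trimethyl-1-[(E)-2-(tributylstannyl)ethenyl]cyclohexane-1,2-diol | CCCC[Sn](CCCC)(CCCC)/C=C/[C@@]1(O)C(C)(C)CCC[C@@]1(C)O
F8 | step 7 | (1R,2R)-2,6,6-trimethyl-1-[(1E,3E)-3-methyl-5-(1-phenyl-1H-tetrazol-5-ylsulfanyl)penta-1,3-dien-1-yl]cyclohexane-1,2-diol | C(/C=C(C)/C=C/[C@@]1(O)C(C)(C)CCC[C@@]1(C)O)Sc1nnnn1-c1ccccc1
F9 | step 7 | (1R,2R)-2,6,6-trimethyl-1-[(1E,3E)-3-methyl-5-(1-phenyl-1H-tetrazol-5-ylsulfonyl)penta-1,3-dien-1-yl]cyclohexane-1,2-diol | C(/C=C(C)/C=C/[C@@]1(O)C(C)(C)CCC[C@@]1(C)O)S(=O)(=O)c1nnnn1-c1ccccc1
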